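Readings and results are simulated for an exercise; the scatter is artificial.

At early times the substrate falls at once in both earlier runs, with no lag, and the examiner starts there.

| setting | spring | winter | flask |
|---|---|---|---|
| substrate | 0.75 M | 1.1 M | 1.5 M |
| gas phase | 200 mM (held) | 200 mM (held) | 200 mM (held) |
| remark | run made earlier | run made earlier |  |
| time |  |  | 15 h |

| run | time / h | target / % | substrate / % |
|---|---|---|---|
| spring | 0.250 | 12.0 | 86.2 |
| spring | 0.500 | 19.7 | 73.7 |
| spring | 1.00 | 24.1 | 53.9 |
| spring | 2.00 | 18.7 | 28.4 |
| spring | 4.00 | 6.1 | 8.8 |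
| spring | 8.00 | 2.3 | 0.5 |
| spring | 15.0 | 0 | 0.2 |
| winter | 0.250 | 10.7 | 84.5 |
| winter | 0.500 | 18.7 | 73.5 |
| winter | 1.00 | 23.6 | 51.7 |
| winter | 2.00 | 18.9 | 29.5 |
| winter | 4.00 | 8.6 | 7.1 |
| winter | 8.00 | 1.9 | 0.8 |
| winter | 15.0 | 1.2 | 2.6 |

(each reading ± 1 percentage point)

- at the start none of the gas is dissolved
- steps that have been proposed: target <-> isomer of the product; gas phase <-> dissolved gas; dissolved gas + target -> over-reacted product; substrate + dissolved gas -> target; dissolved gas + target -> over-reaction product; dissolved gas -> decomposed reagent

* time up to 15 h at which target stands highest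
* the amount of target, in percent of the substrate charged, at that time
* earliest time at which at least nineteen twentieths of that best amount are there
* latest time at which they still are

How fast does the substrate go? Between 1.00 h and 4.00 h it drops from 53.9 % to 8.8 % in the spring run and from 51.7 % to 7.1 % in the winter run. Taking logarithms gives 0.604 h⁻¹ and 0.662 h⁻¹, a gap that a scatter of 1 percentage point on readings this small can produce. I call their mean k, the share of the remaining substrate lost per hour while dissolved gas is frozen at one level, which is 0.633 h⁻¹. It is a pseudo-first-order constant.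

Why freeze the gas? The winter charge is 1.47 times the spring charge, yet target at 1.00 h reads 24.1 % and 23.6 %. Percent curves that lie on each other suggest the same gas level in both runs.

But can the liquid hold that much gas? No. If each substrate takes one gas, the substrate step of the winter run had used 0.531 M by 1.00 h, more than the saturation level of 200 mM. So gas kept flowing in, against a demand of 0.696 M h⁻¹, reckoned with k for the full winter charge.

And the new flask? Reckoned the same way, its full charge asks 0.949 M h⁻¹, and that charge is above both earlier ones, so this is the weak spot. I still commit to the same curve: a peak near 1.00 h at about 23.9 %.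

The forecast agrees on the curve, “I expect the same curve in percent”, but its peak of 24.3 % at 1.05 h stands a little higher and later than mine, with a window from 0.72 h to 1.5 h.

The flask peaks at 1.10 h with 24.1 %, and its window runs from 0.782 h to 1.51 h.

    target ⇌ isomer of the product (K = 2.56, k = 8.87 × 10⁻⁵ s⁻¹)
    gas phase ⇌ dissolved gas, rate k2*(csat - [dissolved gas]) (kL = 0.0207 s⁻¹)
    dissolved gas + target → over-reacted product (k = 1.35 × 10⁻⁴ M⁻¹ s⁻¹)
    substrate + dissolved gas → target (k = 9.33 × 10⁻⁴ M⁻¹ s⁻¹)
    dissolved gas + target → over-reaction product (k = 0.00140 M⁻¹ s⁻¹)
    dissolved gas → decomposed reagent (k = 1.88 × 10⁻⁴ s⁻¹)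

At that peak dissolved gas stands at 0.187 M, which is 93.4 % of saturation. With k, the substrate at the peak should be 49.8 %, and the flask holds 50.7 %. Read at 4.0 h, k gives 7.95 %, and the same flask holds 7.83 %.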